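The upper flavonoid unit is cut at O1–C8a and C4–C4a, so that ring A arrives as 3,5-bis(benzyloxy)benzyne and inserts into the C–O bond of a C3 carboxylic acid. The step exploits the ring A pattern in which O1 (on C8a) and the C4 ketone (on C4a) are ortho and C5, next to C4a, bears oxygen: exactly what carboxylate addition and acyl shift on this unsymmetrical aryne deliver, in one operation and without an acylium ion. The precursor is the (2S)-flavan-fused 2-aryl-2-methoxy-3-(methoxymethoxy)-2,3-dihydrobenzofuran-3-carboxylic acid with C3 already set; acid-mediated ketal exchange then closes ring C and hydrogenolysis frees the phenols.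

Key step: step 13

Locants: flavonoid locants (O1, C2, C3, C4, ring A = C4a to C8a, ring C) are used for the target, and double primes mark the flavan. Tricyclic intermediates are named as furo[2,3-h]chromenes, in which C8 is the later C2 and C9 the later C3.

In step 8 the catalyst enantiomer that gives (2S,8S,9S)-13 is meant; the choice is to be settled on the first run.

Step 1
Reactants: 1 (2S)-naringenin
Product: 2 (2S)-5-hydroxy-2-(4-hydroxyphenyl)-7-(methoxymethoxy)chroman-4-one
Conditions: MOMCl (1.05 equiv), iPr2NEt (1.2 equiv), acetone, 0 °C → rt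
Reagents that add atoms: chloromethyl methyl ether, COCCl
Why: Williamson-type O-alkylation: the 7-OH, para to the carbonyl, is the most acidic phenol and the one ionised by the amine base, the chelated 5-OH is inert, and C2 is not touched.

Step 2
Reactants: 2 (2S)-5-hydroxy-2-(4-hydroxyphenyl)-7-(methoxymethoxy)chroman-4-one
Product: 5 (2S)-2-(4-hydroxyphenyl)-7-(methoxymethoxy)chroman-5-ol, via bis(ethyl carbonate) 3 (not isolated), via aryl ethyl carbonate 4 (not isolated)
Conditions: ClCO2Et (2.5 equiv), Et3N, THF, 0 °C; then NaBH4, THF/H2O, 0 °C → rt; then 2 M NaOH, rt; aq. NH4Cl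
Reagents that add atoms: none
Why: Carbonate-assisted deoxygenation of an ortho-hydroxyaryl ketone: borohydride reduces C4=O, the 5-O-carbonate shifts to the new alkoxide and is expelled to give an ortho-quinone methide that takes a second hydride, hydroxide then cleaves the remaining aryl carbonate, and C2 keeps its (S) configuration because it takes no part.

Step 3
Reactants: 5 (2S)-2-(4-hydroxyphenyl)-7-(methoxymethoxy)chroman-5-ol
Product: 6 (2S)-5-(benzyloxy)-2-[4-(benzyloxy)phenyl]-7-(methoxymethoxy)chroman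
Conditions: BnBr (2.4 equiv), K2CO3, DMF, rt
Reagents that add atoms: benzyl bromide, BrCc1ccccc1
Why: Double Williamson etherification of the two phenols; a flavan has no enolisable position, so the base cannot epimerise C2.

Step 4
Reactants: 6 (2S)-5-(benzyloxy)-2-[4-(benzyloxy)phenyl]-7-(methoxymethoxy)chroman
Product: 7 (2S)-5-(benzyloxy)-2-[4-(benzyloxy)phenyl]-8-iodo-7-(methoxymethoxy)chroman
Conditions: NIS (1.05 equiv), DMF, 0 °C → rt, dark
Reagents that add atoms: N-iodosuccinimide, O=C1CCC(=O)N1I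
Why: Electrophilic aromatic iodination of the trialkoxy ring: C8, flanked by the tied-back pyran oxygen, is less hindered than C6 between two alkoxy groups, which is the known preference of 5,7-dialkoxyflavans, and the monoalkoxy B ring is far less activated.

Step 5
Reactants: 7 (2S)-5-(benzyloxy)-2-[4-(benzyloxy)phenyl]-8-iodo-7-(methoxymethoxy)chroman; 8 1-(benzyloxy)-4-ethynylbenzene
Product: 9 (2S)-5-(benzyloxy)-2-[4-(benzyloxy)phenyl]-8-{[4-(benzyloxy)phenyl]ethynyl}-7-(methoxymethoxy)chroman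
Conditions: PdCl2(PPh3)2 (5 mol%), CuI (10 mol%), Et3N, DMF, 60 °C
Reagents that add atoms: none
Why: Sonogashira coupling of the aryl iodide with the terminal alkyne; the phenol is kept as its MOM ether so that no 5-endo cyclisation to a 3-unsubstituted benzofuran can follow.

Step 6
Reactants: 9 (2S)-5-(benzyloxy)-2-[4-(benzyloxy)phenyl]-8-{[4-(benzyloxy)phenyl]ethynyl}-7-(methoxymethoxy)chroman
Product: 10 (2S)-5-(benzyloxy)-2-[4-(benzyloxy)phenyl]-8-{[4-(benzyloxy)phenyl]ethynyl}chroman-7-ol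
Conditions: 2 M HCl, MeOH/THF, 40 °C
Reagents that add atoms: none
Why: Acid-catalysed transacetalisation removes the aryl MOM ether under conditions that leave the benzyl ethers, the flavan and the diarylalkyne alone.

Step 7
Reactants: 10 (2S)-5-(benzyloxy)-2-[4-(benzyloxy)phenyl]-8-{[4-(benzyloxy)phenyl]ethynyl}chroman-7-ol
Product: 11 methyl (2S)-5-(benzyloxy)-2,8-bis[4-(benzyloxy)phenyl]-3,4-dihydro-2H-furo[2,3-h]chromene-9-carboxylate
Conditions: PdI2 (5 mol%), thiourea (5 mol%), CBr4, Cs2CO3, CO (1 atm), MeOH, 40 °C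
Reagents that add atoms: carbon monoxide, [C-]#[O+]; methanol, CO
Why: Alkoxycarbonylative heteroannulation of an ortho-alkynylphenol under divalent palladium catalysis: anti-oxypalladation by the phenoxide, CO insertion into the vinyl–palladium bond and methanolysis, with CBr4 as reoxidant.

Step 8
Reactants: 11 methyl (2S)-5-(benzyloxy)-2,8-bis[4-(benzyloxy)phenyl]-3,4-dihydro-2H-furo[2,3-h]chromene-9-carboxylate
Product: 13 methyl (2S,8S,9S)-5-(benzyloxy)-2,8-bis[4-(benzyloxy)phenyl]-9-hydroxy-8-methoxy-3,4,8,9-tetrahydro-2H-furo[2,3-h]chromene-9-carboxylate, via benzofuran epoxide 12 (not isolated)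
Conditions: the appropriate enantiomer of the Jacobsen (salen)MnCl complex C36H52ClMnN2O2 (trivalent manganese, 10 mol%), NMO, mCPBA, CH2Cl2, −78 °C; then MeOH, −78 °C → rt
Reagents that add atoms: 3-chloroperbenzoic acid, OOC(=O)c1cccc(Cl)c1; methanol, CO
Why: Proposed new method: the oxo-manganese species formed from mCPBA and NMO should attack the C8=C9 bond side-on and form the C9–O bond first, because the resulting C8 radical is stabilised by the aryl group and the ring oxygen, so catalyst control is needed only at C9, the one centre that survives (C8 is re-set in step 14); cold methanol then opens the labile 8-aryl-8-alkoxy epoxide at C8 with inversion before it can isomerise to a quinone methide and erase C9; the closest known reaction type is the Jacobsen–Katsuki epoxidation of benzo-fused cyclic olefins (indene, chromenes, also tetrasubstituted ones), cis-cinnamate esters and push–pull enol ethers such as isoflavones, joined to the known methanol capture of benzofuran epoxides.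

Step 9
Reactants: 13 methyl (2S,8S,9S)-5-(benzyloxy)-2,8-bis[4-(benzyloxy)phenyl]-9-hydroxy-8-methoxy-3,4,8,9-tetrahydro-2H-furo[2,3-h]chromene-9-carboxylate
Product: 14 methyl (2S,8S,9S)-5-(benzyloxy)-2,8-bis[4-(benzyloxy)phenyl]-8-methoxy-9-(methoxymethoxy)-3,4,8,9-tetrahydro-2H-furo[2,3-h]chromene-9-carboxylate
Conditions: NaH, MOMCl, n-Bu4NI (cat.), THF, 0 °C → rt
Reagents that add atoms: chloromethyl methyl ether, COCCl
Why: Williamson-type alkylation of the sodium alkoxide with the small and very reactive MOMCl reaches even this crowded tertiary alcohol; the ester has no α-hydrogen and the ketal is base-stable.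

Step 10
Reactants: 14 methyl (2S,8S,9S)-5-(benzyloxy)-2,8-bis[4-(benzyloxy)phenyl]-8-methoxy-9-(methoxymethoxy)-3,4,8,9-tetrahydro-2H-furo[2,3-h]chromene-9-carboxylate
Product: 15 (2S,8S,9S)-5-(benzyloxy)-2,8-bis[4-(benzyloxy)phenyl]-8-methoxy-9-(methoxymethoxy)-3,4,8,9-tetrahydro-2H-furo[2,3-h]chromene-9-carboxylic acid
Conditions: LiOH·H2O, THF/MeOH/H2O, 60 °C; then 1 M HCl to pH 4, 0 °C
Reagents that add atoms: lithium hydroxide, [Li+].[OH-]
Why: Saponification (acyl substitution by hydroxide); the neopentyl-type ester needs heat, which is tolerated because no α-hydrogen, ketone or other base-labile group is present, and the cold, weakly acidic work-up spares ketal and MOM ether.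

Step 11
Reactants: 16 3,5-bis(benzyloxy)phenol
Product: 17 3,5-bis(benzyloxy)-2-bromophenol
Conditions: NBS (1.0 equiv), CH2Cl2, −78 °C → 0 °C
Reagents that add atoms: N-bromosuccinimide, O=C1CCC(=O)N1Br
Why: Electrophilic bromination ortho to the free hydroxyl (hydrogen-bond guidance by NBS in CH2Cl2), the para position between two benzyloxy groups being the more hindered one.

Step 12
Reactants: 17 3,5-bis(benzyloxy)-2-bromophenol
Product: 20 3,5-bis(benzyloxy)-2-(trimethylsilyl)phenyl trifluoromethanesulfonate, via aryl trimethylsilyl ether 18 (not isolated), via lithium 2-silylphenoxide 19 (not isolated)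
Conditions: HMDS, THF, 65 °C; evaporate; n-BuLi, THF, −78 °C; Tf2O, −78 °C → rt
Reagents that add atoms: hexamethyldisilazane, C[Si](C)(C)N[Si](C)(C)C; trifluoromethanesulfonic anhydride, O=S(=O)(OS(=O)(=O)C(F)(F)F)C(F)(F)F
Why: O-Silylation, bromine–lithium exchange, 1,3 O-to-C silyl shift (retro-Brook rearrangement) and O-triflation of the resulting phenoxide, the standard entry to ortho-silylaryl triflates; exchange at −78 °C is faster than any attack on the benzyl ethers.

Step 13
Reactants: 15 (2S,8S,9S)-5-(benzyloxy)-2,8-bis[4-(benzyloxy)phenyl]-8-methoxy-9-(methoxymethoxy)-3,4,8,9-tetrahydro-2H-furo[2,3-h]chromene-9-carboxylic acid; 20 3,5-bis(benzyloxy)-2-(trimethylsilyl)phenyl trifluoromethanesulfonate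
Product: 23 [2,4-bis(benzyloxy)-6-hydroxyphenyl][(2S,8S,9R)-5-(benzyloxy)-2,8-bis[4-(benzyloxy)phenyl]-8-methoxy-9-(methoxymethoxy)-3,4,8,9-tetrahydro-2H-furo[2,3-h]chromen-9-yl]methanone, via cesium carboxylate 21 (not isolated), via 3,5-bis(benzyloxy)benzyne 22 (not isolated)
Conditions: CsF (4 equiv), 20 (2 equiv, two portions), THF, 125 °C (sealed tube); aq. NH4Cl
Reagents that add atoms: none
Why: Fluoride removes the silyl group of 20 and triflate leaves, giving aryne 22, whose triple bond is polarised by the flanking 3-benzyloxy group; carboxylate 21 adds through oxygen at the remote aryne carbon (the later C8a), which puts the aryl anion ortho to benzyloxy (the later C4a), where it is inductively stabilised. The anion attacks the aryl ester carbonyl it has just made through a four-membered transition state and the acyl group shifts from oxygen to carbon, releasing the phenoxide that becomes O1. The closest known reaction type is the fluoride-induced insertion of arynes into the C–O bond of carboxylic acids, an anionic ortho-Fries-type shift that gives ortho-hydroxyaryl ketones. No ring closes and no stereocentre forms; C8 and C9 are quaternary, non-enolisable and stay as set. The step needs regioselective aryne capture, secured by the 3-benzyloxy group, and acyl transfer faster than protonation of the aryl anion, favoured by the absence of any OH or NH (MOM on O9, methyl ketal at C8), excess CsF to bind HF and the high temperature. Since the acyl group moves within an anion, no acylium ion forms and carbon monoxide cannot be lost, and the ketal keeps the latent β-ketone masked so that the carboxylate cannot decarboxylate.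

Step 14
Reactants: 23 [2,4-bis(benzyloxy)-6-hydroxyphenyl][(2S,8S,9R)-5-(benzyloxy)-2,8-bis[4-(benzyloxy)phenyl]-8-methoxy-9-(methoxymethoxy)-3,4,8,9-tetrahydro-2H-furo[2,3-h]chromen-9-yl]methanone
Product: 25 penta-O-benzyl ether of the target (all five phenols benzylated; tertiary 3-OH free; ring C closed; cis-fused; 2R,3R,2''S), via 9-hydroxy methyl ketal 24 (not isolated)
Conditions: HCl (1.25 M in MeOH), CH2Cl2, 40 °C; evaporate; PPTS (cat.), toluene, 60 °C
Reagents that add atoms: none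
Why: Acid-catalysed acetal cleavage frees the 3-OH, and under PPTS in toluene the C2 methyl ketal ionises to an oxocarbenium ion that the ring A phenol captures (transketalisation, driven by loss of methanol); the tether lets the phenol reach C2 only on the face cis to C4, so C2 is set (R) by C3, which is not touched.

Step 15
Reactants: 25 penta-O-benzyl ether of the target
Product: 26 target CNP0208300.2 (2R,3R,2''S)
Conditions: H2 (1 atm), Pd/C (10%), EtOAc/MeOH, rt
Reagents that add atoms: none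
Why: Hydrogenolysis of the five aryl benzyl ethers over palladium at 1 atm; the ketal, the tertiary alcohol and the flavan C–O bond are cleaved much more slowly and the aryl ketone is not reduced under these conditions.

Compound list

1 | (2S)-naringenin | O=C1C[C@@H](c2ccc(O)cc2)Oc2cc(O)cc(O)c12 | starting material
2 | (2S)-5-hydroxy-2-(4-hydroxyphenyl)-7-(methoxymethoxy)chroman-4-one | O=C1C[C@@H](c2ccc(O)cc2)Oc2cc(OCOC)cc(O)c12 | intermediate
3 | (2S)-5-[(ethoxycarbonyl)oxy]-2-{4-[(ethoxycarbonyl)oxy]phenyl}-7-(methoxymethoxy)chroman-4-one | O=C1C[C@@H](c2ccc(OC(=O)OCC)cc2)Oc2cc(OCOC)cc(OC(=O)OCC)c12 | intermediate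
4 | ethyl 4-[(2S)-5-hydroxy-7-(methoxymethoxy)chroman-2-yl]phenyl carbonate | C1C[C@@H](c2ccc(OC(=O)OCC)cc2)Oc2cc(OCOC)cc(O)c12 | intermediate
5 | (2S)-2-(4-hydroxyphenyl)-7-(methoxymethoxy)chroman-5-ol | C1C[C@@H](c2ccc(O)cc2)Oc2cc(OCOC)cc(O)c12 | intermediate
6 | (2S)-5-(benzyloxy)-2-[4-(benzyloxy)phenyl]-7-(methoxymethoxy)chroman | C1C[C@@H](c2ccc(OCc3ccccc3)cc2)Oc2cc(OCOC)cc(OCc3ccccc3)c12 | intermediate
7 | (2S)-5-(benzyloxy)-2-[4-(benzyloxy)phenyl]-8-iodo-7-(methoxymethoxy)chroman | C1C[C@@H](c2ccc(OCc3ccccc3)cc2)Oc2c(I)c(OCOC)cc(OCc3ccccc3)c12 | intermediate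
8 | 1-(benzyloxy)-4-ethynylbenzene | C#Cc1ccc(OCc2ccccc2)cc1 | starting material
9 | (2S)-5-(benzyloxy)-2-[4-(benzyloxy)phenyl]-8-{[4-(benzyloxy)phenyl]ethynyl}-7-(methoxymethoxy)chroman | C1C[C@@H](c2ccc(OCc3ccccc3)cc2)Oc2c(C#Cc3ccc(OCc4ccccc4)cc3)c(OCOC)cc(OCc3ccccc3)c12 | intermediate
10 | (2S)-5-(benzyloxy)-2-[4-(benzyloxy)phenyl]-8-{[4-(benzyloxy)phenyl]ethynyl}chroman-7-ol | C1C[C@@H](c2ccc(OCc3ccccc3)cc2)Oc2c(C#Cc3ccc(OCc4ccccc4)cc3)c(O)cc(OCc3ccccc3)c12 | intermediate
11 | methyl (2S)-5-(benzyloxy)-2,8-bis[4-(benzyloxy)phenyl]-3,4-dihydro-2H-furo[2,3-h]chromene-9-carboxylate | C1C[C@@H](c2ccc(OCc3ccccc3)cc2)Oc2c3c(C(=O)OC)c(-c4ccc(OCc5ccccc5)cc4)oc3cc(OCc3ccccc3)c12 | intermediate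
12 | methyl (2S)-5-(benzyloxy)-2,8-bis[4-(benzyloxy)phenyl]-8,9-epoxy-3,4,8,9-tetrahydro-2H-furo[2,3-h]chromene-9-carboxylate (epoxide oxygen on the face of the later 9-OH) | COC(=O)[C@]6(O7)c3c(O[C@]67c2ccc(OCc5ccccc5)cc2)cc(OCc5ccccc5)c4c3O[C@H](c1ccc(OCc5ccccc5)cc1)CC4 | intermediate
13 | methyl (2S,8S,9S)-5-(benzyloxy)-2,8-bis[4-(benzyloxy)phenyl]-9-hydroxy-8-methoxy-3,4,8,9-tetrahydro-2H-furo[2,3-h]chromene-9-carboxylate (8-OMe trans to 9-OH) | COC(=O)[C@]6(O)c3c(O[C@@]6(OC)c2ccc(OCc5ccccc5)cc2)cc(OCc5ccccc5)c4c3O[C@H](c1ccc(OCc5ccccc5)cc1)CC4 | intermediate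
14 | methyl (2S,8S,9S)-5-(benzyloxy)-2,8-bis[4-(benzyloxy)phenyl]-8-methoxy-9-(methoxymethoxy)-3,4,8,9-tetrahydro-2H-furo[2,3-h]chromene-9-carboxylate | COC(=O)[C@]6(OCOC)c3c(O[C@@]6(OC)c2ccc(OCc5ccccc5)cc2)cc(OCc5ccccc5)c4c3O[C@H](c1ccc(OCc5ccccc5)cc1)CC4 | intermediate
15 | (2S,8S,9S)-5-(benzyloxy)-2,8-bis[4-(benzyloxy)phenyl]-8-methoxy-9-(methoxymethoxy)-3,4,8,9-tetrahydro-2H-furo[2,3-h]chromene-9-carboxylic acid | OC(=O)[C@]6(OCOC)c3c(O[C@@]6(OC)c2ccc(OCc5ccccc5)cc2)cc(OCc5ccccc5)c4c3O[C@H](c1ccc(OCc5ccccc5)cc1)CC4 | intermediate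
16 | 3,5-bis(benzyloxy)phenol | Oc1cc(OCc2ccccc2)cc(OCc2ccccc2)c1 | starting material
17 | 3,5-bis(benzyloxy)-2-bromophenol | Oc1cc(OCc2ccccc2)cc(OCc2ccccc2)c1Br | intermediate
18 | [3,5-bis(benzyloxy)-2-bromophenoxy]trimethylsilane | C[Si](C)(C)Oc1cc(OCc2ccccc2)cc(OCc2ccccc2)c1Br | intermediate
19 | lithium 3,5-bis(benzyloxy)-2-(trimethylsilyl)phenoxide | [Li+].[O-]c1cc(OCc2ccccc2)cc(OCc2ccccc2)c1[Si](C)(C)C | intermediate
20 | 3,5-bis(benzyloxy)-2-(trimethylsilyl)phenyl trifluoromethanesulfonate | C[Si](C)(C)c1c(OS(=O)(=O)C(F)(F)F)cc(OCc2ccccc2)cc1OCc1ccccc1 | intermediate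
21 | cesium salt of acid 15 | [Cs+].[O-]C(=O)[C@]6(OCOC)c3c(O[C@@]6(OC)c2ccc(OCc5ccccc5)cc2)cc(OCc5ccccc5)c4c3O[C@H](c1ccc(OCc5ccccc5)cc1)CC4 | intermediate
22 | 3,5-bis(benzyloxy)benzyne (1,2-didehydro-3,5-bis(benzyloxy)benzene) | C1#CC(OCc2ccccc2)=CC(OCc2ccccc2)=C1 | intermediate
23 | [2,4-bis(benzyloxy)-6-hydroxyphenyl][(2S,8S,9R)-5-(benzyloxy)-2,8-bis[4-(benzyloxy)phenyl]-8-methoxy-9-(methoxymethoxy)-3,4,8,9-tetrahydro-2H-furo[2,3-h]chromen-9-yl]methanone | O=C(c2c(OCc5ccccc5)cc(OCc5ccccc5)cc2O)[C@]6(OCOC)c3c(O[C@@]6(OC)c2ccc(OCc5ccccc5)cc2)cc(OCc5ccccc5)c4c3O[C@H](c1ccc(OCc5ccccc5)cc1)CC4 | intermediate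
24 | [2,4-bis(benzyloxy)-6-hydroxyphenyl][(2S,8S,9R)-5-(benzyloxy)-2,8-bis[4-(benzyloxy)phenyl]-9-hydroxy-8-methoxy-3,4,8,9-tetrahydro-2H-furo[2,3-h]chromen-9-yl]methanone | O=C(c2c(OCc5ccccc5)cc(OCc5ccccc5)cc2O)[C@]6(O)c3c(O[C@@]6(OC)c2ccc(OCc5ccccc5)cc2)cc(OCc5ccccc5)c4c3O[C@H](c1ccc(OCc5ccccc5)cc1)CC4 | intermediate
25 | penta-O-benzyl ether of the target (5-, 7-, 4'-, 5''- and 4'''-O-benzyl; 3-OH free; ring C closed, cis-fused; 2R,3R,2''S) | O=C1c2c(OCc3ccccc3)cc(OCc3ccccc3)cc2O[C@@]2(c3ccc(OCc4ccccc4)cc3)Oc3cc(OCc4ccccc4)c4c(c3[C@@]12O)O[C@H](c1ccc(OCc5ccccc5)cc1)CC4 | intermediate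
26 | CNP0208300.2 (2R at the ketal carbon, 3R at the carbinol carbon, 2''S in the flavan; 2-aryl cis to 3-OH) | O=C1c2c(O)cc(O)cc2O[C@@]2(c3ccc(O)cc3)Oc3cc(O)c4c(c3[C@@]12O)O[C@H](c1ccc(O)cc1)CC4 | target

Total step count: 15. Longest linear sequence: 13 steps (steps 1 to 10 and 13 to 15, from 1).

Steps most likely to fail

Step 8. The facial selectivity at C9 may be poor, since the flavan centre is too remote to help, and C9 may be lost if the epoxide opens to the quinone methide before methanol captures it. Fallback from 11: oxidation with dimethyldioxirane (acetone solution) in CH2Cl2/MeOH at −40 °C, a known reaction of benzofurans that needs no catalyst, should give 13 together with its epimer at both ring carbons, methyl (2S,8R,9R)-5-(benzyloxy)-2,8-bis[4-(benzyloxy)phenyl]-9-hydroxy-8-methoxy-3,4,8,9-tetrahydro-2H-furo[2,3-h]chromene-9-carboxylate F1. The two are diastereomers through the flavan centre and are separated by preparative chromatography or fractional crystallisation. The route is rejoined at 13.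

Step 13. The aryl anion may be protonated before the acyl shift, leaving only the aryl ester; the shift may be slow at the crowded carbonyl; and the product phenoxide may be arylated by a second aryne. Fallback from 14 and 17, by carbonyl addition of an aryllithium instead of the aryne:
- Ester 14 is reduced with i-Bu2AlH (CH2Cl2, −78 °C) to the aldehyde (2S,8S)-5-(benzyloxy)-2,8-bis[4-(benzyloxy)phenyl]-8-methoxy-9-(methoxymethoxy)-3,4,8,9-tetrahydro-2H-furo[2,3-h]chromene-9-carbaldehyde F2, configured at C9 as 14.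
- Bromophenol 17 is protected (MOMCl, iPr2NEt, CH2Cl2) as 1,5-bis(benzyloxy)-2-bromo-3-(methoxymethoxy)benzene F3.
- Bromine–lithium exchange on F3 (n-BuLi, THF, −78 °C) and addition to F2 should give the carbinol [2,4-bis(benzyloxy)-6-(methoxymethoxy)phenyl](furochromen-9-yl)methanol F4, as either carbinol epimer.
- Dess–Martin oxidation gives the ketone F5, the ring A O-MOM analogue of 23.
- The conditions of step 14 then remove both MOM groups and close ring C, rejoining the route at 25.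

Step 7. The phenol may cycloisomerise without taking up CO, and CBr4 may brominate the electron-rich ring. Fallback from 7 and 8, by an oxa-Michael addition and intramolecular Heck reaction:
- The MOM group of 7 is removed (2 M HCl, MeOH/THF) to give (2S)-5-(benzyloxy)-2-[4-(benzyloxy)phenyl]-8-iodochroman-7-ol F6.
- Alkyne 8 is carboxylated (n-BuLi, ClCO2Me, THF, −78 °C) to methyl 3-[4-(benzyloxy)phenyl]prop-2-ynoate F7.
- Conjugate addition of F6 to F7 (Cs2CO3, MeCN, 60 °C) gives the aryl enol ether methyl 3-aryloxy-3-[4-(benzyloxy)phenyl]acrylate F8.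
- Intramolecular Heck cyclisation (Pd(OAc)2, PPh3, K2CO3, DMF, 100 °C) closes the furan ring and rejoins the route at 11.

Further compounds

F1 | step 8 | methyl (2S,8R,9R)-5-(benzyloxy)-2,8-bis[4-(benzyloxy)phenyl]-9-hydroxy-8-methoxy-3,4,8,9-tetrahydro-2H-furo[2,3-h]chromene-9-carboxylate | COC(=O)[C@@]6(O)c3c(O[C@]6(OC)c2ccc(OCc5ccccc5)cc2)cc(OCc5ccccc5)c4c3O[C@H](c1ccc(OCc5ccccc5)cc1)CC4
F2 | step 13 | (2S,8S)-5-(benzyloxy)-2,8-bis[4-(benzyloxy)phenyl]-8-methoxy-9-(methoxymethoxy)-3,4,8,9-tetrahydro-2H-furo[2,3-h]chromene-9-carbaldehyde, C9 as in 14 | O=C[C@]6(OCOC)c3c(O[C@@]6(OC)c2ccc(OCc5ccccc5)cc2)cc(OCc5ccccc5)c4c3O[C@H](c1ccc(OCc5ccccc5)cc1)CC4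
F3 | step 13 | 1,5-bis(benzyloxy)-2-bromo-3-(methoxymethoxy)benzene | COCOc1cc(OCc2ccccc2)cc(OCc2ccccc2)c1Br
F4 | step 13 | [2,4-bis(benzyloxy)-6-(methoxymethoxy)phenyl][(2S,8S)-5-(benzyloxy)-2,8-bis[4-(benzyloxy)phenyl]-8-methoxy-9-(methoxymethoxy)-3,4,8,9-tetrahydro-2H-furo[2,3-h]chromen-9-yl]methanol, C9 as in 14, carbinol centre as either epimer | OC(c2c(OCc5ccccc5)cc(OCc5ccccc5)cc2OCOC)[C@]6(OCOC)c3c(O[C@@]6(OC)c2ccc(OCc5ccccc5)cc2)cc(OCc5ccccc5)c4c3O[C@H](c1ccc(OCc5ccccc5)cc1)CC4
F5 | step 13 | [2,4-bis(benzyloxy)-6-(methoxymethoxy)phenyl][(2S,8S,9R)-5-(benzyloxy)-2,8-bis[4-(benzyloxy)phenyl]-8-methoxy-9-(methoxymethoxy)-3,4,8,9-tetrahydro-2H-furo[2,3-h]chromen-9-yl]methanone | O=C(c2c(OCc5ccccc5)cc(OCc5ccccc5)cc2OCOC)[C@]6(OCOC)c3c(O[C@@]6(OC)c2ccc(OCc5ccccc5)cc2)cc(OCc5ccccc5)c4c3O[C@H](c1ccc(OCc5ccccc5)cc1)CC4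
F6 | step 7 | (2S)-5-(benzyloxy)-2-[4-(benzyloxy)phenyl]-8-iodochroman-7-ol | C1C[C@@H](c2ccc(OCc3ccccc3)cc2)Oc2c(I)c(O)cc(OCc3ccccc3)c12
F7 | step 7 | methyl 3-[4-(benzyloxy)phenyl]prop-2-ynoate | COC(=O)C#Cc1ccc(OCc2ccccc2)cc1
F8 | step 7 | methyl 3-({(2S)-5-(benzyloxy)-2-[4-(benzyloxy)phenyl]-8-iodochroman-7-yl}oxy)-3-[4-(benzyloxy)phenyl]prop-2-enoate, either alkene isomer | COC(=O)C=C(Oc1cc(OCc2ccccc2)c2CC[C@@H](c3ccc(OCc4ccccc4)cc3)Oc2c1I)c1ccc(OCc2ccccc2)cc1
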